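N5 lies between C6 and the methine C9a, and C9a carries the four-carbon arm C1–C2–C3–C4 that ends on the same nitrogen. Ring B is therefore a cyclopentanone (C6 as C=O, C7, C8, C9, C9a) plus one inserted nitrogen, and ring A is the tether of an intramolecular azide–ketone ring expansion.
Locants (quinolizidine numbering, same in both halves): ring A = N5–C4–C3(Me)–C2(=O)–C1–C9a, ring B = N5–C6–C7–C8–C9–C9a. C1 of each half is tied to C9 of the other by (CH2)5, giving a 16-membered carbocycle. Half A has H-1/H-9a cis; half B is all-equatorial.
Cuts: C2=O back to CHOH and C6H2 back to a lactam C=O; the carbocycle between the third and fourth carbon (counted from C9) of each pentamethylene chain (ring-closing metathesis, Wittig); then, in each half and in one operation, N5–C9a, N5–C6 and C1–C9a. Folding O–C2, C1 and the first two chain carbons into a butenolide makes C1 an electrophile for C9a.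
Forward: azido butenolide 8 (five steps) and racemic silyl enol ether 11 (one step) enter a Michael/Schmidt cascade that builds rings A and B of both halves (13, 15). Wittig coupling and then ring-closing metathesis make the macrocycle; hydrogenation, LiAlH4 and Swern oxidation finish.
Stereochemistry: C3 and the helper centre C2 come from an Evans syn aldol. C1 is set by addition anti to the C2 side chain of the butenolide. C9a is set anti to the C9 substituent and then carried to nitrogen with retention. The halves share C1/C3 but are mirror images at C9/C9a, so each antipode of racemic 11 serves one half.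

Key step: step 7

Assumption: steps 7 and 8 are one flask operation on racemic 11, written as two steps because each antipode gives one product (13 and 15 are diastereomers, separated on silica); the anomeric centres of lactols 20 and 23 and the geometry of the metathesis alkene in 25 are left undefined because they vanish later; the small azides 5, 7 and 8 are kept in solution at or below 40 °C.

Step 1
Reactants: 1 (S)-4-benzyl-3-propionyloxazolidin-2-one; 2 acrolein
Product: 3 syn-aldol imide
Conditions: Bu2BOTf, Et3N, CH2Cl2, 0 °C; 2, −78 → 0 °C; H2O2, MeOH, pH 7 buffer
Reagents that add atoms: none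
Why: Evans syn aldol reaction: the Z-configured dibutylboron enolate of 1 adds to acrolein through a chair-like Zimmerman–Traxler transition state on the face away from the benzyl group, which sets the future C3 (methyl) and the helper carbinol centre C2 in a syn relation under auxiliary control.

Step 2
Reactants: 3 syn-aldol imide
Product: 4 (2R,3R)-2-methylpent-4-ene-1,3-diol
Conditions: LiBH4, MeOH (1 equiv), Et2O, 0 °C
Reagents that add atoms: none
Why: Reductive cleavage of the N-acyl oxazolidinone with LiBH4 attacks only the exocyclic imide carbonyl, so the future C4 arrives as CH2OH, the auxiliary is released intact and neither stereocentre nor the vinyl group is touched.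

Step 3
Reactants: 4 (2R,3R)-2-methylpent-4-ene-1,3-diol
Product: 5 (3R,4R)-5-azido-4-methylpent-1-en-3-ol
Conditions: PPh3, diisopropyl azodicarboxylate, (PhO)2P(O)N3, THF, 0 → 23 °C
Reagents that add atoms: diphenylphosphoryl azide [N-]=[N+]=NP(=O)(Oc1ccccc1)Oc1ccccc1
Why: Mitsunobu azidation is selective for the unhindered primary hydroxyl group, whose alkoxyphosphonium salt forms faster than that of the secondary allylic alcohol, and the SN2 displacement takes place at a CH2 group so that no stereocentre is involved.

Step 4
Reactants: 5 (3R,4R)-5-azido-4-methylpent-1-en-3-ol; 6 acryloyl chloride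
Product: 7 azido allyl acrylate
Conditions: Et3N, CH2Cl2, −20 → 0 °C
Reagents that add atoms: none
Why: O-Acylation of the remaining secondary allylic alcohol with an acid chloride and an amine base breaks no bond at the carbinol carbon, so C2 keeps its configuration.

Step 5
Reactants: 7 azido allyl acrylate
Product: 8 azido butenolide
Conditions: second-generation Grubbs catalyst RuCl2(=CHPh)(PCy3)(H2IMes) (5 mol %), CH2Cl2 (0.01 M), 40 °C
Reagents that add atoms: none
Why: Ring-closing metathesis of an allyl acrylate to a but-2-enolide is a standard use of the second-generation catalyst, tolerates alkyl azides, is driven by loss of ethene and leaves C2 (now C5 of the furanone) and C3 untouched.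

Step 6
Reactants: 9 cyclopent-2-en-1-one; 10 but-3-en-1-ylmagnesium bromide
Product: 11 racemic silyl enol ether
Conditions: CuBr·SMe2 (5 mol %), Me3SiCl, DMPU, THF, −78 °C; Et3N, pentane, cold aq. NaHCO3
Reagents that add atoms: chlorotrimethylsilane C[Si](C)(C)Cl
Why: Copper-catalysed conjugate addition of a Grignard reagent accelerated by Me3SiCl traps the enolate regiospecifically as the silyl enol ether with its double bond next to the new C9 stereocentre, and the racemate is wanted because the two halves of the target have opposite configuration at C9 and C9a.

Step 7
Reactants: 8 azido butenolide; 11 racemic silyl enol ether (the (R)-antipode reacts here)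
Product: 13 half A lactam lactone, via half A keto azide 12 (not isolated)
Conditions: 8 and 11 in CH2Cl2, −78 °C, TiCl4 (1.1 equiv) added last, 2 h; MeOH (1.1 equiv), −78 °C; TiCl4 (2.5 equiv), −78 → 23 °C, 12 h; aq. NaHCO3; silica gel (separates 13 from 15)
Reagents that add atoms: none
Why: Proposed new method: TiCl4 activates butenolide 8 for a Mukaiyama–Michael attack by C9a of (R)-11 (new C1–C9a bond); loss of Me3SiCl and protonation of the titanium lactone enolate by the added MeOH leave the TiCl4-bound cyclopentanone 12, whose carbonyl carbon C6 is attacked on warming by the azide nitrogen (seven-membered azidohydrin, 7-exo-trig), after which C9a migrates from C6 to nitrogen anti-periplanar to the departing N2. The closest known reaction types are the Mukaiyama–Michael addition of silyl enol ethers to unsaturated carbonyl acceptors, the TiCl4-promoted intramolecular Schmidt reaction of 2-(4-azidobutyl)cycloalkanones and Lewis-acid domino Diels–Alder/Schmidt sequences, and only their coupling in one flask is new. The 1,2-shift closes ring A (N5–C9a bond, the seven-membered azidohydrin contracting to the six-membered ring) and at the same time widens the five-membered carbocycle C6–C7–C8–C9–C9a to the six-membered lactam ring B by inserting N5 between C6 and C9a. C1 is set by attack on the butenolide face anti to the C2 side chain, and C9a by attack on the enol ether face anti to the C9 butenyl group (trans, also the thermodynamic result), and C9a is then carried to nitrogen with retention. The step needs three selectivities: Michael addition must outrun attack of the azide on the activated butenolide (the enol ether is far more nucleophilic, the temperature is low and TiCl4 is added last), the azide must attack the ketone and not the lactone carbonyl (higher electrophilicity and feasible ring size), and C9a must migrate rather than C7 (only the tether-bearing carbon can lie anti to N2 in the bicyclic aminodiazonium ion). The lactone ring meanwhile masks O–C2 as an acid-stable ester and holds C2 at the alcohol level, so C1 and C3 cannot epimerise and the H-1/H-9a cis relation of half A is fixed kinetically.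

Step 8
Reactants: 8 azido butenolide; 11 racemic silyl enol ether (the (S)-antipode reacts here)
Product: 15 half B lactam lactone, via half B keto azide 14 (not isolated)
Conditions: same flask and conditions as step 7; 15 separated from 13 on silica gel
Reagents that add atoms: none
Why: Proposed new method: the same TiCl4-mediated Mukaiyama–Michael/intramolecular Schmidt cascade as in step 7 (Michael attack anti to the C2 side chain, azide addition to the TiCl4-bound ketone 14, anti-periplanar 1,2-shift of C9a with retention and loss of N2; closest known types again the Mukaiyama–Michael addition and the TiCl4-promoted intramolecular Schmidt reaction) acts on the (S)-antipode of 11, so that C1, C2 and C3 come out as in 13 while C9 and C9a are mirror-imaged, which gives the all-equatorial half B.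

Step 9
Reactants: 15 half B lactam lactone
Product: 17 half B alcohol, via half B aldehyde 16 (not isolated)
Conditions: O3, CH2Cl2–MeOH, −78 °C; NaBH4, −78 → 0 °C
Reagents that add atoms: ozone [O-][O+]=O
Why: Ozonolysis with reductive NaBH4 work-up cleaves the only C=C bond of 15 and trims the side chain to the three carbons needed, while NaBH4 at or below 0 °C leaves the γ-lactone and the tertiary lactam alone.

Step 10
Reactants: 17 half B alcohol
Product: 19 half B phosphonium bromide, via half B bromide 18 (not isolated)
Conditions: CBr4, PPh3, CH2Cl2, 0 °C; solvent change to MeCN, PPh3, 82 °C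
Reagents that add atoms: carbon tetrabromide BrC(Br)(Br)Br; triphenylphosphine c1ccc(cc1)P(c1ccccc1)c1ccccc1
Why: Appel bromination of the primary alcohol followed without purification by SN2 quaternisation of PPh3 with the unhindered primary bromide 18 is the standard entry to a non-stabilised Wittig salt and touches no stereocentre.

Step 11
Reactants: 13 half A lactam lactone
Product: 20 half A lactol
Conditions: iBu2AlH (1.2 equiv), CH2Cl2, −78 °C; aq. KNaC4H4O6 (tartrate)
Reagents that add atoms: none
Why: Partial reduction of a γ-lactone with iBu2AlH at −78 °C stops at the stable aluminium hemiacetal, and the strained trans-fused lactone is far more electrophilic than the tertiary lactam, which is left intact together with the alkene.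

Step 12
Reactants: 19 half B phosphonium bromide; 20 half A lactol
Product: 22 seco dimer, via half B ylide 21 (not isolated)
Conditions: 19, NaN(SiMe3)2 (1 equiv), THF, −78 → 0 °C; 20 pre-treated with NaN(SiMe3)2 (1 equiv), THF, −78 °C; mixed, −78 → 23 °C
Reagents that add atoms: none
Why: Wittig olefination of a lactol through its open hydroxy aldehyde form, the classical prostaglandin-type chain extension, joins the two halves; the aldehyde bears an α-CH2 group so that no stereocentre can epimerise, the phosphonium CH2 is more acidic than the lactone α-CH2, and the mainly Z geometry is irrelevant because the alkene is hydrogenated later.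

Step 13
Reactants: 22 seco dimer
Product: 23 seco dimer lactol
Conditions: iBu2AlH (2.2 equiv), CH2Cl2, −78 °C; aq. KNaC4H4O6 (tartrate)
Reagents that add atoms: none
Why: The same partial lactone reduction as in step 11, with one extra equivalent of iBu2AlH consumed by the free hydroxyl group, again spares both tertiary lactams and all alkenes.

Step 14
Reactants: 23 seco dimer lactol
Product: 24 diene diol
Conditions: Ph3PCH3Br, KOtBu, THF, 0 → 23 °C
Reagents that add atoms: methyltriphenylphosphonium bromide C[P+](c1ccccc1)(c1ccccc1)c1ccccc1.[Br-]
Why: Wittig methylenation of the lactol through its open form gives the allyl group on C1 of half B and frees the second C2 hydroxyl group, again without an epimerisable centre next to the aldehyde.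

Step 15
Reactants: 24 diene diol
Product: 25 macrocyclic diene
Conditions: first-generation Grubbs catalyst RuCl2(=CHPh)(PCy3)2 (10 mol %), CH2Cl2 (0.5 mM), 40 °C
Reagents that add atoms: none
Why: Ring-closing metathesis of two unhindered terminal alkenes at high dilution closes the 16-membered carbocycle with loss of ethene, and the first-generation catalyst is chosen because it hardly attacks 1,2-disubstituted alkenes, so that the Wittig alkene is not scrambled into head-to-head isomers.

Step 16
Reactants: 25 macrocyclic diene
Product: 26 saturated bis-lactam diol
Conditions: H2 (1 atm), Pd on carbon, EtOAc–EtOH, 23 °C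
Reagents that add atoms: none
Why: Heterogeneous catalytic hydrogenation saturates both disubstituted alkenes, which erases the undefined alkene geometry, and does not affect lactams, alcohols or stereocentres.

Step 17
Reactants: 26 saturated bis-lactam diol
Product: 27 diamino diol
Conditions: LiAlH4, THF, 66 °C; H2O, aq. NaOH
Reagents that add atoms: none
Why: LiAlH4 reduces both tertiary δ-lactams to tertiary amines, turning each C6 carbonyl helper into the C6 methylene group of ring B, while the C2 alkoxides are inert and no stereocentre is next to an acidic position.

Step 18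
Reactants: 27 diamino diol
Product: 28 target CNP0268544.1
Conditions: (COCl)2, DMSO, CH2Cl2, −78 °C; Et3N, −78 → −30 °C; cold pH 7 buffer
Reagents that add atoms: none
Why: Swern oxidation tolerates tertiary amines and runs below −30 °C under only briefly basic conditions, so both helper carbinols should become the C2 ketones without enolisation at C1 and C3 or retro-Mannich opening, which matters for the contra-thermodynamic half A.

Compound list
1 | (S)-4-benzyl-3-propionyloxazolidin-2-one | CCC(=O)N1[C@@H](Cc2ccccc2)COC1=O | starting material
2 | acrolein | C=CC=O | starting material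
3 | syn-aldol imide, (S)-4-benzyl-3-[(2S,3R)-3-hydroxy-2-methylpent-4-enoyl]oxazolidin-2-one | C=C[C@@H](O)[C@H](C)C(=O)N1[C@@H](Cc2ccccc2)COC1=O | intermediate
4 | (2R,3R)-2-methylpent-4-ene-1,3-diol | C=C[C@@H](O)[C@H](C)CO | intermediate
5 | (3R,4R)-5-azido-4-methylpent-1-en-3-ol | C=C[C@@H](O)[C@H](C)CN=[N+]=[N-] | intermediate
6 | acryloyl chloride | C=CC(=O)Cl | starting material
7 | azido allyl acrylate, (3R,4R)-5-azido-4-methylpent-1-en-3-yl acrylate | C=CC(=O)O[C@H](C=C)[C@H](C)CN=[N+]=[N-] | intermediate
8 | azido butenolide, (R)-5-[(R)-1-azidopropan-2-yl]furan-2(5H)-one | C[C@H](CN=[N+]=[N-])[C@@H]1OC(=O)C=C1 | intermediate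
9 | cyclopent-2-en-1-one | O=C1CCC=C1 | starting material
10 | but-3-en-1-ylmagnesium bromide | C=CCC[Mg]Br | starting material
11 | racemic silyl enol ether, [3-(but-3-en-1-yl)cyclopent-1-en-1-yl]oxy(trimethyl)silane | C=CCCC1CCC(O[Si](C)(C)C)=C1 | intermediate
12 | half A keto azide, (2R,3R)-2-{(2R,3S)-2-[(R)-1-azidopropan-2-yl]-5-oxooxolan-3-yl}-3-(but-3-en-1-yl)cyclopentan-1-one (ring substituents trans) | C[C@H](CN=[N+]=[N-])[C@@H]1OC(=O)C[C@H]1[C@@H]2C(=O)CC[C@H]2CCC=C | intermediate
13 | half A lactam lactone, (1S,2S,3R,9R,9aR)-9-(but-3-en-1-yl)-3-methyl-6-oxoquinolizidine with a trans-fused γ-lactone bridge C1–CH2–C(=O)–O–C2 (H-1/H-9a cis, H-9/H-9a trans) | C[C@@H]1CN2C(=O)CC[C@@H](CCC=C)[C@@H]2[C@@H]3CC(=O)O[C@@H]13 | intermediate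
14 | half B keto azide, (2S,3S)-cyclopentanone diastereomer of 12 with the same lactone and side-chain centres | C[C@H](CN=[N+]=[N-])[C@@H]1OC(=O)C[C@H]1[C@H]2C(=O)CC[C@@H]2CCC=C | intermediate
15 | half B lactam lactone, (1S,2S,3R,9S,9aS)-diastereomer of 13 (H-1/H-9a trans, H-9/H-9a trans, all ring substituents equatorial) | C[C@@H]1CN2C(=O)CC[C@H](CCC=C)[C@H]2[C@@H]3CC(=O)O[C@@H]13 | intermediate
16 | half B aldehyde, 15 with a 3-oxopropyl group at C9 | C[C@@H]1CN2C(=O)CC[C@H](CCC=O)[C@H]2[C@@H]3CC(=O)O[C@@H]13 | intermediate
17 | half B alcohol, 15 with a 3-hydroxypropyl group at C9 | C[C@@H]1CN2C(=O)CC[C@H](CCCO)[C@H]2[C@@H]3CC(=O)O[C@@H]13 | intermediate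
18 | half B bromide, 15 with a 3-bromopropyl group at C9 (spatial arrangement as in 15) | C[C@@H]1CN2C(=O)CC[C@H](CCCBr)[C@H]2[C@@H]3CC(=O)O[C@@H]13 | intermediate
19 | half B phosphonium bromide, 15 with a 3-(triphenylphosphonio)propyl group at C9 (spatial arrangement as in 15) | C[C@@H]1CN2C(=O)CC[C@H](CCC[P+](c3ccccc3)(c3ccccc3)c3ccccc3)[C@H]2[C@@H]3CC(=O)O[C@@H]13.[Br-] | intermediate
20 | half A lactol, 13 with the lactone C=O reduced to CH(OH) (anomers) | C[C@@H]1CN2C(=O)CC[C@@H](CCC=C)[C@@H]2[C@@H]3CC(O)O[C@@H]13 | intermediate
21 | half B ylide, triphenylphosphorane from 19 | C[C@@H]1CN2C(=O)CC[C@H](CCC=P(c3ccccc3)(c3ccccc3)c3ccccc3)[C@H]2[C@@H]3CC(=O)O[C@@H]13 | intermediate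
22 | seco dimer: half A (free 2-OH, 9-butenyl) joined from C1 through CH2–CH=CH–CH2–CH2 (Z) to C9 of the half B lactam lactone | C[C@@H]1CN2C(=O)CC[C@@H](CCC=C)[C@@H]2[C@H](C/C=C\CC[C@H]3CCC(=O)N4C[C@@H](C)[C@@H]5OC(=O)C[C@H]5[C@H]34)[C@H]1O | intermediate
23 | seco dimer lactol, 22 with the lactone C=O reduced to CH(OH) (anomers) | C[C@@H]1CN2C(=O)CC[C@@H](CCC=C)[C@@H]2[C@H](C/C=C\CC[C@H]3CCC(=O)N4C[C@@H](C)[C@@H]5OC(O)C[C@H]5[C@H]34)[C@H]1O | intermediate
24 | diene diol: as 22 but half B carries allyl at C1 and a free 2-OH | C[C@@H]1CN2C(=O)CC[C@@H](CCC=C)[C@@H]2[C@H](C/C=C\CC[C@H]3CCC(=O)N4C[C@@H](C)[C@H](O)[C@@H](CC=C)[C@H]34)[C@H]1O | intermediate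
25 | macrocyclic diene: 16-membered carbocycle closed, bis-lactam diol with one Z alkene and one alkene of undefined geometry | C[C@@H]1CN2C(=O)CC[C@H]3CCC=CC[C@@H]4[C@@H](O)[C@H](C)CN5C(=O)CC[C@H](CC/C=C\C[C@H]([C@H]1O)[C@@H]32)[C@@H]45 | intermediate
26 | saturated bis-lactam diol: half A (1S,2S,3R,9R,9aR), half B (1S,2S,3R,9S,9aS), C6 and C6' as lactam C=O, each 2-OH trans to the C1 chain and to the C3 methyl group | C[C@@H]1CN2C(=O)CC[C@H]3CCCCC[C@@H]4[C@@H](O)[C@H](C)CN5C(=O)CC[C@H](CCCCC[C@H]([C@H]1O)[C@@H]32)[C@@H]45 | intermediate
27 | diamino diol: 26 with both lactam C=O groups reduced to CH2 | C[C@@H]1CN2CCC[C@H]3CCCCC[C@@H]4[C@@H](O)[C@H](C)CN5CCC[C@H](CCCCC[C@H]([C@H]1O)[C@@H]32)[C@@H]45 | intermediate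
28 | target CNP0268544.1: macrocyclic bis(3-methylquinolizidin-2-one), half A (1S,3R,9R,9aR), half B (1S,3R,9S,9aS) | C[C@@H]1CN2CCC[C@H]3CCCCC[C@@H]4C(=O)[C@H](C)CN5CCC[C@H](CCCCC[C@H](C1=O)[C@@H]32)[C@@H]45 | target

Total step count: 18 numbered steps (17 flask operations, because steps 7 and 8 share one flask).
Longest linear sequence: 15 steps (1–5, 8–10, 12–18).

Steps most likely to fail

Step 7.
- **What may go wrong:** the activated butenolide may be captured by its own azide before the hindered Michael bond forms. The azide may also fail to add to the ketone, because a seven-membered azidohydrin and a twist-boat ring A (H-1/H-9a cis next to a planar lactam nitrogen) are required. The wrong ring carbon might migrate.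
- **Fallback (sets out from 8 and 11, comes back at 13):** only the Mukaiyama–Michael stage is run with TiCl4 at −78 °C and quenched cold, and keto azide 12 is isolated. PMe3 in THF then reduces the azide, and the iminophosphorane closes onto the ketone (Staudinger reduction, intramolecular aza-Wittig reaction) to the half A bicyclic imine F1. One equivalent of mCPBA at −78 °C oxidises the C=N bond, faster than the terminal alkene, to the half A spiro-oxaziridine F2. Irradiation at 254 nm in MeCN then brings about the known photochemical oxaziridine-to-lactam ring expansion, in which the C–C bond anti to the nitrogen lone pair (C6–C9a in the tethered system) migrates with retention, and gives 13.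

Step 8.
- **What may go wrong:** the same competition between azide self-capture and Michael addition, unequal consumption of the two antipodes of 11, and difficult separation of the two diastereomeric products.
- **Fallback (sets out from 8 and 11, comes back at 15):** keto azide 14 is isolated from the cold-quenched Michael reaction and separated from 12 at this less polar stage. PMe3 gives the half B bicyclic imine F3, mCPBA gives the half B spiro-oxaziridine F4, and photolysis at 254 nm gives 15 by the same known ring expansion.

Step 18.
- **What may go wrong:** enolisation at C1 or C3, or retro-Mannich opening of the freshly formed β-amino ketone of half A during base treatment or purification. This would drain it towards the all-equatorial diastereomer.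
- **Fallback (sets out from 26, comes back at 28):** the order of events is changed. Dess–Martin periodinane in CH2Cl2 oxidises the diol while both nitrogens are still non-basic lactams, giving the diketo bis-lactam F5. Both tertiary lactams are then reduced chemoselectively by hydrosilylation with Zn(OAc)2 (catalytic) and (EtO)3SiH in THF at 40 °C, a method that tolerates ketones. The target 28 then appears only in the last, neutral operation.

Further compounds
F1 | step 7 | half A bicyclic imine | C[C@@H]1CN=C2CC[C@@H](CCC=C)[C@@H]2[C@@H]3CC(=O)O[C@@H]13
F2 | step 7 | half A spiro-oxaziridine | C[C@@H]1CN2OC23CC[C@@H](CCC=C)[C@@H]3[C@@H]4CC(=O)O[C@@H]14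
F3 | step 8 | half B bicyclic imine | C[C@@H]1CN=C2CC[C@H](CCC=C)[C@H]2[C@@H]3CC(=O)O[C@@H]13
F4 | step 8 | half B spiro-oxaziridine | C[C@@H]1CN2OC23CC[C@H](CCC=C)[C@H]3[C@@H]4CC(=O)O[C@@H]14
F5 | step 18 | diketo bis-lactam | C[C@@H]1CN2C(=O)CC[C@H]3CCCCC[C@@H]4C(=O)[C@H](C)CN5C(=O)CC[C@H](CCCCC[C@H](C1=O)[C@@H]32)[C@@H]45
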